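**Strategy.** The target is treated as the acid-cyclised form of a C2-symmetric trimer: both trans-2,3-diaryl-2,3-dihydrobenzofuran rings (O1–C2–C3–C3a–C7a, each 2R,3R) sit on the central benzene ring on either side of the carbon that carries the CH2 of the seven-membered ring. Each of these five-membered rings is made from a six-membered δ-lactone. A double Perkin-type ring contraction of a bis(trans-3-bromo-4-aryl-3,4-dihydrocoumarin) extrudes the lactone carbonyl carbons as carboxyl groups; the lactone C4 stereocentres, set by catalyst-controlled CuH reduction, become C3 of each dihydrobenzofuran. The carboxyl groups are then exchanged for 4-methoxyphenyl groups. Suzuki coupling, Friedel–Crafts closure of the seven-membered ring and demethylation finish the synthesis.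

Key step: step 5

Remark (assumption): the CuH/(R)-DTBM-SEGPHOS catalyst is assumed to give the 4R,6R series from bis-coumarin 6; if a trial on a mono-coumarin model shows the opposite sense, (S)-DTBM-SEGPHOS is used and nothing else changes.

**Step 1**
Reactants: 1 1-bromo-3,5-dimethoxybenzene; 2 3,5-dimethoxybenzoyl chloride
Product: 4 (2-bromo-4,6-dihydroxy-1,3-phenylene)bis[(3,5-dimethoxyphenyl)methanone], via bis-ketone dimethyl ether 3 (not isolated)
Conditions: 2 (2.4 equiv), AlCl3 (2.6 equiv), CH2Cl2, 0 °C → rt; then, on the crude diketone, BCl3 (3 equiv), CH2Cl2, −78 → 0 °C; aq. HCl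
Reagents that add atoms: none
Why: Double Friedel–Crafts acylation should go to the two positions flanking bromine (each para to one OMe and ortho to the other, whereas the site between the two OMe groups is the more shielded), and BCl3 should then cleave only the two methyl ethers that can form a six-membered boron chelate with the new ketones (chelation-controlled ortho-demethylation), leaving the four OMe groups of the benzoyl rings.

**Step 2**
Reactants: 4 (2-bromo-4,6-dihydroxy-1,3-phenylene)bis[(3,5-dimethoxyphenyl)methanone]; 5 (triphenylphosphoranylidene)ketene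
Product: 6 5-bromo-4,6-bis(3,5-dimethoxyphenyl)-2H,8H-pyrano[3,2-g]chromene-2,8-dione
Conditions: 5 (2.4 equiv), toluene, 110 °C
Reagents that add atoms: none
Why: Each phenol should add to the cumulated ylide to give an aryl (triphenylphosphoranylidene)acetate, which closes the α-pyranone ring by intramolecular Wittig olefination of the neighbouring diaryl ketone (coumarin synthesis from o-hydroxyaryl ketones); no stereocentre is formed.

**Step 3**
Reactants: 6 5-bromo-4,6-bis(3,5-dimethoxyphenyl)-2H,8H-pyrano[3,2-g]chromene-2,8-dione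
Product: 7 (4R,6R)-5-bromo-4,6-bis(3,5-dimethoxyphenyl)-3,4,6,7-tetrahydro-2H,8H-pyrano[3,2-g]chromene-2,8-dione
Conditions: Cu(OAc)2·H2O (5 mol%), (R)-DTBM-SEGPHOS (5.5 mol%), (EtO)2MeSiH (2.4 equiv), t-BuOH (2.4 equiv), toluene/THF, 0 °C → rt
Reagents that add atoms: none
Why: Copper hydride asymmetric conjugate reduction of β,β-diaryl enoates (4-arylcoumarins) delivers hydride to C4 and C6 under ligand control, so both stereocentres are set by the catalyst (4R,6R), and a wrong-face event at one ring ends in the separable meso isomer, which should raise the enantiomeric purity of the C2-symmetric product.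

**Step 4**
Reactants: 7 (4R,6R)-5-bromo-4,6-bis(3,5-dimethoxyphenyl)-3,4,6,7-tetrahydro-2H,8H-pyrano[3,2-g]chromene-2,8-dione
Product: 8 (3S,4R,6R,7S)-3,5,7-tribromo-4,6-bis(3,5-dimethoxyphenyl)-3,4,6,7-tetrahydro-2H,8H-pyrano[3,2-g]chromene-2,8-dione
Conditions: LiHMDS (2.2 equiv), THF, −78 °C; then BrCCl2CCl2Br (2.4 equiv), −78 °C; AcOH quench
Reagents that add atoms: 1,2-dibromo-1,1,2,2-tetrachloroethane, BrC(Cl)(Cl)C(Cl)(Cl)Br
Why: α-Bromination of the bis(lactone enolate) with a bromine source that does not attack the dimethoxyarenes; bromine should enter each enolate on the face opposite to the adjacent aryl group, setting C3 and C7 as S (3,4-trans), a configuration that is not carried into the target.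

**Step 5**
Reactants: 8 (3S,4R,6R,7S)-3,5,7-tribromo-4,6-bis(3,5-dimethoxyphenyl)-3,4,6,7-tetrahydro-2H,8H-pyrano[3,2-g]chromene-2,8-dione
Product: 10 (2R,3R,5R,6R)-4-bromo-3,5-bis(3,5-dimethoxyphenyl)-2,3,5,6-tetrahydrobenzo[1,2-b:5,4-b']difuran-2,6-dicarboxylic acid, via dimethyl diester 9 (not isolated)
Conditions: K2CO3 (4 equiv), MeOH/THF 3:1, 0 °C → rt; then LiOH·H2O (6 equiv), H2O, rt; 1 M HCl
Reagents that add atoms: methanol, CO (methoxy groups of 9); lithium hydroxide, [Li+].[OH-] (hydroxyl oxygen of each carboxyl group of 10)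
Why: Methoxide opens each aryl δ-lactone at the acyl carbon and the phenoxide so released displaces the bromide on the α-carbon of the new methyl ester, so that (coumarin numbering for each half) the six-membered ring O1–C2(=O)–C3–C4–C4a–C8a is replaced by the five-membered ring O1–C3–C4–C4a–C8a with the former carbonyl carbon C2 outside the ring as CO2Me. The closest known reaction is the Perkin coumarin-to-benzofuran ring contraction, used here in its 3,4-dihydro (α-bromo-dihydrocoumarin) form. Each dihydrofuran ring closes by a 5-exo-tet intramolecular Williamson substitution. C3 of each new ring is the untouched C4 of the lactone (R), and the new C2 stereocentre arises by inversion at the C–Br carbon (3S → 2R, trans to the 3-aryl group), although this centre is only provisional because step 6 sets it again. The step needs substitution to win over E2 loss of HBr, which would give the achiral 3,3-diarylacrylate; the weakly basic phenoxide, the fast five-membered closure at 0 °C and the lack of an anti-periplanar H/Br pair in the trans lactone should secure this, and the hindered aryl bromide is inert. Lithium hydroxide then saponifies both esters in the same flask.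

**Step 6**
Reactants: 10 (2R,3R,5R,6R)-4-bromo-3,5-bis(3,5-dimethoxyphenyl)-2,3,5,6-tetrahydrobenzo[1,2-b:5,4-b']difuran-2,6-dicarboxylic acid; 11 4-iodoanisole
Product: 12 (2R,3R,5R,6R)-4-bromo-3,5-bis(3,5-dimethoxyphenyl)-2,6-bis(4-methoxyphenyl)-2,3,5,6-tetrahydrobenzo[1,2-b:5,4-b']difuran
Conditions: 11 (4 equiv), Ir[dF(CF3)ppy]2(dtbbpy)PF6 (2 mol%), NiCl2·glyme (20 mol%), dtbbpy (20 mol%), Cs2CO3 (3 equiv), DMF, blue LEDs, rt
Reagents that add atoms: none
Why: Metallaphotoredox decarboxylative arylation of α-oxy acids: each carboxylate is oxidised and loses CO2 to give the C2 (C6) α-aryloxy radical, which is captured by the aryl–nickel species from 4-iodoanisole and coupled on the face opposite to the neighbouring C3 (C5) aryl group, so C2 and C6 are set R (trans) by the adjacent stereocentres, while the electron-rich, doubly ortho-substituted C–Br bond should be far slower than the aryl iodide in oxidative addition.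

**Step 7**
Reactants: 13 2,4-dimethoxybenzaldehyde; 14 bis(4,4,5,5-tetramethyl-1,3,2-dioxaborolan-2-yl)methane
Product: 15 (E)-2-[2-(2,4-dimethoxyphenyl)ethenyl]-4,4,5,5-tetramethyl-1,3,2-dioxaborolane
Conditions: 14 (1.1 equiv), LiTMP (1.2 equiv), THF, 0 °C; then 13, 0 °C → rt; sat. NH4Cl
Reagents that add atoms: none
Why: Boron-Wittig olefination: the lithiated geminal bis(boronate) adds to the aldehyde and elimination of the O–B unit should give the E-alkenyl boronate; no stereocentre is formed and the alkene geometry is not critical for step 9.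

**Step 8**
Reactants: 12 (2R,3R,5R,6R)-4-bromo-3,5-bis(3,5-dimethoxyphenyl)-2,6-bis(4-methoxyphenyl)-2,3,5,6-tetrahydrobenzo[1,2-b:5,4-b']difuran; 15 (E)-2-[2-(2,4-dimethoxyphenyl)ethenyl]-4,4,5,5-tetramethyl-1,3,2-dioxaborolane
Product: 16 (2R,3R,5R,6R)-4-[(E)-2-(2,4-dimethoxyphenyl)ethenyl]-3,5-bis(3,5-dimethoxyphenyl)-2,6-bis(4-methoxyphenyl)-2,3,5,6-tetrahydrobenzo[1,2-b:5,4-b']difuran
Conditions: 15 (1.5 equiv), Pd(OAc)2 (5 mol%), SPhos (10 mol%), K3PO4 (3 equiv), toluene/H2O 10:1, 100 °C
Reagents that add atoms: none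
Why: Suzuki–Miyaura coupling with a bulky dialkylbiarylphosphine ligand suited to doubly ortho-substituted aryl bromides and an unhindered alkenyl boronate; the base cannot epimerise the diarylmethine or benzylic ether stereocentres, and no new stereocentre is formed.

**Step 9**
Reactants: 16 (2R,3R,5R,6R)-4-[(E)-2-(2,4-dimethoxyphenyl)ethenyl]-3,5-bis(3,5-dimethoxyphenyl)-2,6-bis(4-methoxyphenyl)-2,3,5,6-tetrahydrobenzo[1,2-b:5,4-b']difuran
Product: 17 octa-O-methyl ether of the target (all five stereocentres R)
Conditions: CF3CO2H (5 equiv), CH2Cl2, −20 °C → rt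
Reagents that add atoms: none
Why: Protonation of the stilbene at the carbon attached to the central ring gives the 2,4-dimethoxybenzylic cation, which is attacked by the ortho carbon of either of the two homotopic 3,5-dimethoxyphenyl rings in an intramolecular Friedel–Crafts alkylation that closes the seven-membered ring; the new CH(aryl) stereocentre is set by the adjacent dihydrobenzofuran, the aryl group being expected on the ring face opposite to C2 of that dihydrobenzofuran (R) under these reversible conditions, as in the acid cyclisation of ε-viniferin-type stilbenes.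

**Step 10**
Reactants: 17 octa-O-methyl ether of the target
Product: 18 target CNP0154047.1
Conditions: BBr3 (20 equiv), CH2Cl2, −78 °C → rt; MeOH, then H2O
Reagents that add atoms: none
Why: Lewis acid cleavage of all eight aryl methyl ethers (BBr3 demethylation); the cold, aprotic conditions are chosen so that the benzylic C–O bonds of the dihydrobenzofurans are not ionised and the five stereocentres are kept.

**Compound list**
1 | 1-bromo-3,5-dimethoxybenzene | COc1cc(Br)cc(OC)c1 | starting material
2 | 3,5-dimethoxybenzoyl chloride | COc1cc(cc(OC)c1)C(Cl)=O | starting material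
3 | (2-bromo-4,6-dimethoxy-1,3-phenylene)bis[(3,5-dimethoxyphenyl)methanone] | COc1cc(OC)c(C(=O)c2cc(OC)cc(OC)c2)c(Br)c1C(=O)c1cc(OC)cc(OC)c1 | intermediate
4 | (2-bromo-4,6-dihydroxy-1,3-phenylene)bis[(3,5-dimethoxyphenyl)methanone] | Oc1cc(O)c(C(=O)c2cc(OC)cc(OC)c2)c(Br)c1C(=O)c1cc(OC)cc(OC)c1 | intermediate
5 | (triphenylphosphoranylidene)ketene | O=C=C=P(c1ccccc1)(c1ccccc1)c1ccccc1 | starting material
6 | 5-bromo-4,6-bis(3,5-dimethoxyphenyl)-2H,8H-pyrano[3,2-g]chromene-2,8-dione | O=C1C=C(c2cc(OC)cc(OC)c2)c2c(O1)cc1OC(=O)C=C(c3cc(OC)cc(OC)c3)c1c2Br | intermediate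
7 | (4R,6R)-5-bromo-4,6-bis(3,5-dimethoxyphenyl)-3,4,6,7-tetrahydro-2H,8H-pyrano[3,2-g]chromene-2,8-dione | O=C1C[C@H](c2cc(OC)cc(OC)c2)c2c(O1)cc1OC(=O)C[C@H](c3cc(OC)cc(OC)c3)c1c2Br | intermediate
8 | (3S,4R,6R,7S)-3,5,7-tribromo-4,6-bis(3,5-dimethoxyphenyl)-3,4,6,7-tetrahydro-2H,8H-pyrano[3,2-g]chromene-2,8-dione | O=C1[C@@H](Br)[C@H](c2cc(OC)cc(OC)c2)c2c(O1)cc1OC(=O)[C@@H](Br)[C@H](c3cc(OC)cc(OC)c3)c1c2Br | intermediate
9 | dimethyl (2R,3R,5R,6R)-4-bromo-3,5-bis(3,5-dimethoxyphenyl)-2,3,5,6-tetrahydrobenzo[1,2-b:5,4-b']difuran-2,6-dicarboxylate | COC(=O)[C@@H]1Oc2cc3O[C@@H](C(=O)OC)[C@H](c4cc(OC)cc(OC)c4)c3c(Br)c2[C@H]1c1cc(OC)cc(OC)c1 | intermediate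
10 | (2R,3R,5R,6R)-4-bromo-3,5-bis(3,5-dimethoxyphenyl)-2,3,5,6-tetrahydrobenzo[1,2-b:5,4-b']difuran-2,6-dicarboxylic acid | OC(=O)[C@@H]1Oc2cc3O[C@@H](C(O)=O)[C@H](c4cc(OC)cc(OC)c4)c3c(Br)c2[C@H]1c1cc(OC)cc(OC)c1 | intermediate
11 | 4-iodoanisole | COc1ccc(I)cc1 | starting material
12 | (2R,3R,5R,6R)-4-bromo-3,5-bis(3,5-dimethoxyphenyl)-2,6-bis(4-methoxyphenyl)-2,3,5,6-tetrahydrobenzo[1,2-b:5,4-b']difuran | COc1ccc(cc1)[C@@H]1Oc2cc3O[C@@H](c4ccc(OC)cc4)[C@H](c4cc(OC)cc(OC)c4)c3c(Br)c2[C@H]1c1cc(OC)cc(OC)c1 | intermediate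
13 | 2,4-dimethoxybenzaldehyde | COc1ccc(C=O)c(OC)c1 | starting material
14 | bis(4,4,5,5-tetramethyl-1,3,2-dioxaborolan-2-yl)methane | CC1(C)OB(CB2OC(C)(C)C(C)(C)O2)OC1(C)C | starting material
15 | (E)-2-[2-(2,4-dimethoxyphenyl)ethenyl]-4,4,5,5-tetramethyl-1,3,2-dioxaborolane | COc1ccc(/C=C/B2OC(C)(C)C(C)(C)O2)c(OC)c1 | intermediate
16 | (2R,3R,5R,6R)-4-[(E)-2-(2,4-dimethoxyphenyl)ethenyl]-3,5-bis(3,5-dimethoxyphenyl)-2,6-bis(4-methoxyphenyl)-2,3,5,6-tetrahydrobenzo[1,2-b:5,4-b']difuran | COc1ccc(cc1)[C@@H]1Oc2cc3O[C@@H](c4ccc(OC)cc4)[C@H](c4cc(OC)cc(OC)c4)c3c(/C=C/c4ccc(OC)cc4OC)c2[C@H]1c1cc(OC)cc(OC)c1 | intermediate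
17 | octa-O-methyl ether of the target (all five stereocentres R) | COc1ccc([C@@H]2Oc3cc4c5c(c3[C@H]2c2cc(OC)cc(OC)c2)C[C@H](c2ccc(OC)cc2OC)c2c(OC)cc(OC)cc2[C@H]5[C@H](c2ccc(OC)cc2)O4)cc1 | intermediate
18 | CNP0154047.1 (all five stereocentres R) | Oc1ccc([C@@H]2Oc3cc4c5c(c3[C@H]2c2cc(O)cc(O)c2)C[C@H](c2ccc(O)cc2O)c2c(O)cc(O)cc2[C@H]5[C@H](c2ccc(O)cc2)O4)cc1 | target

**Step count and risks**
Total step count: 10. Longest linear sequence: 9 (steps 1–6 and 8–10; step 7 is a one-step side branch).

Steps most likely to fail: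

- **Step 6 (double decarboxylative arylation).** The C2 radical may be reduced (protodecarboxylation) before nickel captures it. Nickel may also insert into the central C–Br bond, or the second coupling may stall. The fallback replaces photoredox generation from the free acid by thermal coupling of a pre-activated ester. Setting out from 10, esterification with N-hydroxyphthalimide (N,N'-diisopropylcarbodiimide, DMAP, CH2Cl2) gives the bis(N-acyloxyphthalimide) ester F2. This is coupled with commercial 4-methoxyphenylzinc iodide under Fe(acac)3/dppBz catalysis (THF, rt), a catalyst that does not insert into aryl bromides. Aryl transfer to the C2 radical is again expected trans to the C3 aryl group, and the fallback returns to the route at 12.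

- **Step 3 (double asymmetric conjugate reduction).** Hydride delivery to the β-carbons, which are crowded by the peri bromine, may be slow. Facial selectivity may be eroded, or the lactones may be over-reduced to lactols. The fallback uses resolution in place of asymmetric catalysis. Setting out from 6, conjugate reduction with lithium tri-sec-butylborohydride (THF, −78 °C) gives the stereorandom tetrahydro bis-lactone F1. The meso isomer is removed by chromatography and the C2-symmetric pair is resolved on a chiral stationary phase. The (4R,6R) enantiomer rejoins the route at 7.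

- **Step 8 (Suzuki coupling at the doubly ortho-substituted bromide).** Oxidative addition or transmetalation may be too slow, so that protodebromination or boronate decomposition takes over. The fallback uses carbonyl olefination in place of cross-coupling. Setting out from 12, bromine–lithium exchange (t-BuLi, THF, −78 °C) and formylation with DMF give the 4-carbaldehyde F3. Horner–Wadsworth–Emmons reaction with diethyl (2,4-dimethoxybenzyl)phosphonate F4 (NaH, THF, 0 °C → rt) forms the E-stilbene. F4 is made from commercial 2,4-dimethoxybenzyl alcohol and triethyl phosphite with ZnI2. The fallback returns to the route at 16.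

**Further compounds**
F1 | step 3 | 5-bromo-4,6-bis(3,5-dimethoxyphenyl)-3,4,6,7-tetrahydro-2H,8H-pyrano[3,2-g]chromene-2,8-dione, stereorandom mixture (4R,6R/4S,6S pair and meso) | O=C1CC(c2cc(OC)cc(OC)c2)c2c(O1)cc1OC(=O)CC(c3cc(OC)cc(OC)c3)c1c2Br
F2 | step 6 | bis(1,3-dioxoisoindolin-2-yl) (2R,3R,5R,6R)-4-bromo-3,5-bis(3,5-dimethoxyphenyl)-2,3,5,6-tetrahydrobenzo[1,2-b:5,4-b']difuran-2,6-dicarboxylate | O=C(ON1C(=O)c2ccccc2C1=O)[C@@H]1Oc2cc3O[C@@H](C(=O)ON4C(=O)c5ccccc5C4=O)[C@H](c4cc(OC)cc(OC)c4)c3c(Br)c2[C@H]1c1cc(OC)cc(OC)c1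
F3 | step 8 | (2R,3R,5R,6R)-3,5-bis(3,5-dimethoxyphenyl)-2,6-bis(4-methoxyphenyl)-2,3,5,6-tetrahydrobenzo[1,2-b:5,4-b']difuran-4-carbaldehyde | COc1ccc(cc1)[C@@H]1Oc2cc3O[C@@H](c4ccc(OC)cc4)[C@H](c4cc(OC)cc(OC)c4)c3c(C=O)c2[C@H]1c1cc(OC)cc(OC)c1
F4 | step 8 | diethyl (2,4-dimethoxybenzyl)phosphonate | CCOP(=O)(Cc1ccc(OC)cc1OC)OCC
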